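**Plan**
- Numbering: ring A = C1–C5/C10, ring B = C5–C10, side chain from C11; β is the face of the C10 methyl. Retrosynthesis: the C3 ketal and O8 silyl group come off last and the C7 oxygen is put back; then C8–OH, C9–C11 (homofarnesyl) and C8–CH3 are cut to a Δ8-en-7-one; finally C4–C5 is cut to open ring A.
- Enabling feature: H-5 and the C10 methyl are cis, the gem-dimethyl carbon C4 is the α-carbon of the C3 ketone, and C5 becomes an enone β-carbon once C7 carries a carbonyl. Ring B can therefore start as an achiral cyclohexa-2,5-dienone whose quaternary carbon is C10.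
- Forward order: dienone 7 (ring B) is built in steps 1–3 and ring A closes on it in step 4. Then follow the C8 methyl (steps 6–7), the C9 chain (step 10, chain made in steps 8–9), the C8 hydroxyl (step 11) and removal of the C7 oxygen (steps 12–16).
- Stereochemistry: C5/C10 absolute from the chiral amine, their cis relation from the tether; C9 from addition to the convex β-face; C8 from enolate oxidation anti to the C9 chain and the C10 methyl; the E-alkenes come unchanged from farnesyl bromide.

Key step: step 4

Remark: which enantiotopic arm a given cinchona-derived amine selects cannot be predicted with confidence; the pseudoenantiomer that furnishes 8 as drawn is the one used.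

**Step 1**
Reactants: 1 propanal; 2 isopropyl vinyl ketone
Product: 3 2,6-dimethyl-5-oxoheptanal (racemic)
Conditions: Et2NH (20 mol%), excess 1, neat, rt
Reagents that add atoms: none
Why: Amine-catalysed Michael addition of the aldehyde enamine to the vinyl ketone gives the 5-oxo aldehyde; the stereocentre formed is inconsequential because C2 becomes the quaternary carbon of the achiral dienone.

**Step 2**
Reactants: 3 2,6-dimethyl-5-oxoheptanal; 4 methyl vinyl ketone
Product: 6 4-methyl-4-(4-methyl-3-oxopentyl)cyclohex-2-en-1-one, via Michael adduct 5 (not isolated)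
Conditions: conc. H2SO4 (cat.), toluene, 45 °C, then reflux (Dean–Stark)
Reagents that add atoms: none
Why: Robinson annulation of an α-branched aldehyde: acid-catalysed Michael addition to methyl vinyl ketone, then aldol condensation of the methyl ketone onto the aldehyde, gives the 4,4-disubstituted cyclohexenone; the isopropyl ketone arm cannot condense to a stable enone.

**Step 3**
Reactants: 6 4-methyl-4-(4-methyl-3-oxopentyl)cyclohex-2-en-1-one
Product: 7 4-methyl-4-(4-methyl-3-oxopentyl)cyclohexa-2,5-dien-1-one
Conditions: DDQ (1.5 equiv), 1,4-dioxane, reflux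
Reagents that add atoms: none
Why: DDQ dehydrogenation of the cyclohexenone through its dienol should give the cross-conjugated dienone, the isolated isopropyl ketone enolising far less readily.

**Step 4**
Reactants: 7 4-methyl-4-(4-methyl-3-oxopentyl)cyclohexa-2,5-dien-1-one
Product: 8 (5S,10R)-cis-fused 4,4,10-trimethyl-Δ8-ene-3,7-dione [(4aR,8aS)-4a,8,8-trimethyl-4a,5,6,8a-tetrahydronaphthalene-2,7(1H,8H)-dione]
Conditions: 9-amino-9-deoxy-epi-quinidine or 9-amino-9-deoxy-epi-quinine (20 mol%, whichever leads to the 5S,10R series), CF3CO2H (40 mol%), toluene, 40 °C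
Reagents that add atoms: none
Why: Proposed new method: the primary amine condenses with the C3 ketone, and the more substituted C3=C4 secondary enamine adds through C4 to C5 of one enone arm, the acid co-catalyst relaying the proton to the emerging C6–C7 enolate before hydrolysis frees 8 and the amine; the C2=C3 enamine forms reversibly but is a dead end because it could close only a four-membered ring. The closest known reaction types are the amine-catalysed desymmetrising intramolecular Michael additions of aldehyde-, malonate- and keto-ester-tethered 4,4-disubstituted cyclohexadienones and the quaternary-carbon-forming Michael additions of secondary enamines of α-branched ketones; the acyclic isopropyl ketone donor is the untested element. Ring A closes in a 6-(enolendo)-exo-trig mode, with the enamine double bond inside and the C5=C6 acceptor bond outside the new ring. The cis relation of C5 to C10 is enforced by the substrate, since the three-atom tether C1–C2–C3 anchored on C10 can bring C4 onto the axial trajectory at C5 only from its own face, which leaves H-5 and the C10 methyl on the opposite, common face. The absolute configuration of both centres is decided by the catalyst, whose protonated quinuclidine can hydrogen-bond to the dienone carbonyl and hold one of the two enantiotopic arms next to the enamine. Arm discrimination is therefore the only selectivity the step must find, because the dienone has no enolisable hydrogen, C2 cannot cyclise and the surviving enone arm of 8 is out of reach of a second addition.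

**Step 5**
Reactants: 8 cis-enedione
Product: 9 C3 ethylene ketal of 8 (3,3-ethylenedioxy-Δ8-en-7-one; 5β-H, 10β-CH3)
Conditions: Me3SiOCH2CH2OSiMe3, Me3SiOTf (5 mol%), CH2Cl2, −78 → −20 °C
Reagents that add atoms: 1,2-bis(trimethylsilyloxy)ethane, C[Si](C)(C)OCCO[Si](C)(C)C
Why: Silyl-triflate-catalysed ketalisation with the bis-silylated glycol reacts with saturated ketones at low temperature and leaves conjugated enones untouched, so C3 is masked selectively before the organometallic and hydride steps.

**Step 6**
Reactants: 9 ketal enone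
Product: 10 8-iodo-Δ8-en-7-one C3 ketal
Conditions: I2, pyridine, CH2Cl2, 0 °C → rt
Reagents that add atoms: iodine, II
Why: α-Iodination of the enone by the iodine–pyridine addition–elimination sequence (pyridine adds at C9, the enolate is iodinated at C8, pyridine is expelled) is well established for 4,4-disubstituted cyclohexenones.

**Step 7**
Reactants: 10 α-iodo enone
Product: 11 8-methyl-Δ8-en-7-one C3 ketal
Conditions: MeB(OH)2, Pd(OAc)2 (5 mol%), SPhos (10 mol%), K3PO4, toluene/H2O, 80 °C
Reagents that add atoms: methylboronic acid, CB(O)O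
Why: Suzuki–Miyaura coupling of the α-iodoenone installs the C8 methyl first, so that the later conjugate addition generates the fully substituted C7–C8 enolate regiospecifically, a site that deprotonation of the saturated ketone would not select.

**Step 8**
Reactants: 12 (2E,6E)-farnesyl bromide
Product: 13 (3E,7E)-homofarnesyl phenyl sulfide
Conditions: PhSMe, n-BuLi, DABCO, THF, 0 °C; then 12, −78 → 0 °C
Reagents that add atoms: thioanisole (as its lithio derivative), CSc1ccccc1
Why: SN2 alkylation of the sulfur-stabilised carbanion by the primary allylic bromide adds one carbon without allylic transposition or loss of alkene geometry.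

**Step 9**
Reactants: 13 homofarnesyl phenyl sulfide
Product: 15 (3E,7E)-homofarnesyl iodide, via sulfonium iodide 14 (not isolated)
Conditions: MeI (excess), NaI, DMF, 70 °C
Reagents that add atoms: methyl iodide, CI
Why: S-Methylation turns the sulfide into a sulfonium leaving group, which iodide displaces at the unhindered primary homoallylic carbon (SN2).

**Step 10**
Reactants: 11 8-methyl enone ketal; 15 homofarnesyl iodide
Product: 17 trimethylsilyl enol ether (C7–OSiMe3, Δ7, 8-methyl, 9β-homofarnesyl, C3 ketal), via homofarnesylmagnesium iodide 16 (not isolated)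
Conditions: 15, Mg, Et2O, rt; then CuBr·SMe2 (10 mol%), HMPA, Me3SiCl, 11, THF, −78 → −40 °C; Et3N quench
Reagents that add atoms: chlorotrimethylsilane, C[Si](C)(C)Cl
Why: Copper-catalysed, silyl-chloride-accelerated conjugate addition of the Grignard reagent should reach the hindered α-methyl enone and give the C7–C8 silyl enol ether regiospecifically; C9 is set by axial attack on the convex β-face (the face of the C10 methyl and H-5), because ring A with C4 and its α-methyl closes the α-face.

**Step 11**
Reactants: 17 silyl enol ether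
Product: 19 8α-hydroxy-8β-methyl-9β-homofarnesyl-7-ketone C3 ketal, via lithium enolate 18 (not isolated)
Conditions: MeLi, THF, 0 °C → rt; then 2-(phenylsulfonyl)-3-phenyloxaziridine, −78 °C; NH4Cl (aq)
Reagents that add atoms: 2-(phenylsulfonyl)-3-phenyloxaziridine, O=S(=O)(c1ccccc1)N1OC1c1ccccc1
Why: MeLi releases the lithium enolate regiospecifically and the N-sulfonyloxaziridine transfers oxygen to C8 (Davis oxidation) without touching the trisubstituted alkenes; attack anti to the C9 chain and the C10 methyl places the hydroxyl α and leaves the C8 methyl β.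

**Step 12**
Reactants: 19 α-hydroxy ketone
Product: 20 8α-triethylsilyloxy-7-ketone C3 ketal
Conditions: Et3SiOTf, 2,6-lutidine, CH2Cl2, −78 → 0 °C
Reagents that add atoms: triethylsilyl trifluoromethanesulfonate, CC[Si](CC)(CC)OS(=O)(=O)C(F)(F)F
Why: Silylation of the tertiary alcohol with the silyl triflate keeps O8 from cyclising onto the thiocarbonyl group or being deoxygenated in steps 14–15.

**Step 13**
Reactants: 20 silyloxy ketone
Product: 21 C7 alcohol (8α-triethylsilyloxy, C3 ketal; C7 configuration left open, both epimers carried on)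
Conditions: LiAlH4, Et2O, −20 → 0 °C
Reagents that add atoms: none
Why: Hydride reduction of the hindered C7 ketone, with C3 masked as the ketal and the silyl ether inert; the new C7 stereocentre is removed in step 15, so its configuration is immaterial.

**Step 14**
Reactants: 21 C7 alcohol
Product: 22 C7 O-(imidazol-1-ylthiocarbonyl) derivative
Conditions: 1,1'-thiocarbonyldiimidazole, DMAP, toluene, 90 °C
Reagents that add atoms: 1,1'-thiocarbonyldiimidazole, S=C(n1ccnc1)n1ccnc1
Why: Acyl transfer from thiocarbonyldiimidazole to the secondary C7 alcohol gives the thiocarbonyl derivative needed for radical deoxygenation (first half of the Barton–McCombie reaction).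

**Step 15**
Reactants: 22 thiocarbonyl imidazolide
Product: 23 7-deoxy compound (8α-triethylsilyloxy, C3 ketal)
Conditions: Bu3SnH (0.1 M), AIBN (cat.), toluene, 100 °C
Reagents that add atoms: none
Why: Barton–McCombie deoxygenation: the stannyl radical adds to C=S and the C7–O bond fragments to a secondary radical that Bu3SnH should reduce faster than it could add to a chain alkene, while the silyl ether and isolated alkenes stay inert.

**Step 16**
Reactants: 23 silyl ether ketal
Product: 25 IN0671 (target), via ketal alcohol 24 (not isolated)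
Conditions: Bu4NF, THF, rt → 40 °C; then 1 M HCl (aq), rt
Reagents that add atoms: water, O
Why: Fluoride cleaves the tertiary silyl ether and brief dilute aqueous acid then hydrolyses the dioxolane, conditions that should be too mild to dehydrate the C8 carbinol or protonate the trisubstituted alkenes.

**Compound list**
1 | propanal | CCC=O | starting material
2 | isopropyl vinyl ketone (4-methylpent-1-en-3-one) | C=CC(=O)C(C)C | starting material
3 | 2,6-dimethyl-5-oxoheptanal (racemic) | CC(C)C(=O)CCC(C)C=O | intermediate
4 | methyl vinyl ketone (but-3-en-2-one) | C=CC(C)=O | starting material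
5 | 2,6-dimethyl-5-oxo-2-(3-oxobutyl)heptanal (racemic Michael adduct) | CC(C)C(=O)CCC(C)(C=O)CCC(C)=O | intermediate (not isolated)
6 | 4-methyl-4-(4-methyl-3-oxopentyl)cyclohex-2-en-1-one (racemic) | CC(C)C(=O)CCC1(C)CCC(=O)C=C1 | intermediate
7 | 4-methyl-4-(4-methyl-3-oxopentyl)cyclohexa-2,5-dien-1-one (achiral) | CC(C)C(=O)CCC1(C)C=CC(=O)C=C1 | intermediate
8 | (4aR,8aS)-4a,8,8-trimethyl-4a,5,6,8a-tetrahydronaphthalene-2,7(1H,8H)-dione; cis-fused, 5β-H, 10β-CH3 | O=C1C=C[C@@]2(C)CCC(=O)C(C)(C)[C@H]2C1 | intermediate
9 | C3 ethylene ketal of 8 (Δ8-en-7-one) | O=C1C=C[C@@]2(C)CCC3(OCCO3)C(C)(C)[C@H]2C1 | intermediate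
10 | 8-iodo-Δ8-en-7-one C3 ketal | O=C1C(I)=C[C@@]2(C)CCC3(OCCO3)C(C)(C)[C@H]2C1 | intermediate
11 | 8-methyl-Δ8-en-7-one C3 ketal | O=C1C(C)=C[C@@]2(C)CCC3(OCCO3)C(C)(C)[C@H]2C1 | intermediate
12 | (2E,6E)-farnesyl bromide | CC(C)=CCC/C(C)=C/CC/C(C)=C/CBr | starting material
13 | phenyl (3E,7E)-4,8,12-trimethyltrideca-3,7,11-trien-1-yl sulfide | CC(C)=CCC/C(C)=C/CC/C(C)=C/CCSc1ccccc1 | intermediate
14 | methyl(phenyl)[(3E,7E)-4,8,12-trimethyltrideca-3,7,11-trien-1-yl]sulfonium iodide | CC(C)=CCC/C(C)=C/CC/C(C)=C/CC[S+](C)c1ccccc1.[I-] | intermediate (not isolated)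
15 | (3E,7E)-1-iodo-4,8,12-trimethyltrideca-3,7,11-triene (homofarnesyl iodide) | CC(C)=CCC/C(C)=C/CC/C(C)=C/CCI | intermediate
16 | [(3E,7E)-4,8,12-trimethyltrideca-3,7,11-trien-1-yl]magnesium iodide | CC(C)=CCC/C(C)=C/CC/C(C)=C/CC[Mg]I | intermediate (not isolated)
17 | C7 trimethylsilyl enol ether (Δ7), 8-methyl, 9β-homofarnesyl (9α-H), 5β-H, 10β-CH3, C3 ketal | CC(C)=CCC/C(C)=C/CC/C(C)=C/CC[C@@H]1[C@@]2(C)CCC3(OCCO3)C(C)(C)[C@H]2CC(O[Si](C)(C)C)=C1C | intermediate
18 | lithium C7–C8 enolate corresponding to 17 | CC(C)=CCC/C(C)=C/CC/C(C)=C/CC[C@@H]1[C@@]2(C)CCC3(OCCO3)C(C)(C)[C@H]2CC(O[Li])=C1C | intermediate (not isolated)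
19 | 8α-hydroxy-8β-methyl-9β-homofarnesyl-7-ketone, C3 ketal | CC(C)=CCC/C(C)=C/CC/C(C)=C/CC[C@@H]1[C@@]2(C)CCC3(OCCO3)C(C)(C)[C@H]2CC(=O)[C@@]1(C)O | intermediate
20 | 8α-triethylsilyl ether of 19 | CC(C)=CCC/C(C)=C/CC/C(C)=C/CC[C@@H]1[C@@]2(C)CCC3(OCCO3)C(C)(C)[C@H]2CC(=O)[C@@]1(C)O[Si](CC)(CC)CC | intermediate
21 | C7 alcohol from 20 (C7 epimers, configuration left open) | CC(C)=CCC/C(C)=C/CC/C(C)=C/CC[C@@H]1[C@@]2(C)CCC3(OCCO3)C(C)(C)[C@H]2CC(O)[C@@]1(C)O[Si](CC)(CC)CC | intermediate
22 | C7 O-(imidazol-1-ylthiocarbonyl) derivative of 21 | CC(C)=CCC/C(C)=C/CC/C(C)=C/CC[C@@H]1[C@@]2(C)CCC3(OCCO3)C(C)(C)[C@H]2CC(OC(=S)n4ccnc4)[C@@]1(C)O[Si](CC)(CC)CC | intermediate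
23 | 7-deoxy compound: 8α-triethylsilyloxy, C3 ketal | CC(C)=CCC/C(C)=C/CC/C(C)=C/CC[C@@H]1[C@@]2(C)CCC3(OCCO3)C(C)(C)[C@H]2CC[C@@]1(C)O[Si](CC)(CC)CC | intermediate
24 | 8α-hydroxy C3 ethylene ketal (ketal alcohol) | CC(C)=CCC/C(C)=C/CC/C(C)=C/CC[C@@H]1[C@@]2(C)CCC3(OCCO3)C(C)(C)[C@H]2CC[C@@]1(C)O | intermediate (not isolated)
25 | IN0671: (5S,8R,9R,10S)-8-hydroxy-4,4,8,10-tetramethyl-9-[(3E,7E)-4,8,12-trimethyltrideca-3,7,11-trienyl]-cis-decalin-3-one | CC(C)=CCC/C(C)=C/CC/C(C)=C/CC[C@@H]1[C@@]2(C)CCC(=O)C(C)(C)[C@H]2CC[C@@]1(C)O | target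

**Count and risks**

Total step count: 16. Longest linear sequence: 14 steps (steps 1–7 and 10–16, from propanal); the side chain 15 takes 2 steps and joins at step 10.

Steps most likely to fail:

1. Step 4. Enamine formation at the hindered isopropyl ketone may be too slow, or discrimination of the two enone arms too weak, so that conversion or enantiomeric purity falls short. The fallback replaces asymmetric catalysis by resolution and sets out from 7. Ring closure with catalytic KOt-Bu in t-BuOH/THF at 0 °C (enolate Michael addition; again only the C4 enolate can cyclise) should give the racemic cis-enedione, that is 8 together with its (5R,10S)-antipode F1. Ketalisation of the mixture at C3 with (R,R)-hydrobenzoin (TsOH cat., benzene, Dean–Stark) should give the (R,R)-hydrobenzoin ketal of 8 F2 and the (R,R)-hydrobenzoin ketal of the antipode F3, which are diastereomers and are separated by chromatography or crystallisation. Hydrolysis of F2 (TsOH, acetone/H2O) returns to the route at 8.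

2. Step 10. The Grignard reagent may add to the wrong face of C9, or with poor facial selectivity, because the convex face carries the neighbouring C10 methyl. The fallback sets C9 by protonation instead of by C–C bond formation and sets out from 11. The same addition is run without regard to its facial outcome and may give the C9-epimeric silyl enol ether F4 alone or mixed with 17. Saegusa–Ito oxidation (Pd(OAc)2, MeCN, rt) converts this material into the 8-methyl-9-homofarnesyl-Δ8-en-7-one F5, in which C9 is trigonal. Reduction with Li in NH3/THF (t-BuOH 1 equiv, −78 °C) should protonate C9 axially on the α-face of the more stable cis-decalin conformer (chain equatorial and β) and leave lithium enolate 18. Silylation of 18 (Me3SiCl, Et3N) returns to the route at 17.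

3. Step 14. Thioacylation of the neopentyl-type C7 hydroxyl may stall, or the silyl group may migrate to O7 on heating, so that the radical precursor is not obtained cleanly. The fallback removes the C7 oxygen by hydride opening of an epoxide and sets out from 19. Hydroxyl-directed reduction with Me4NBH(OAc)3 (AcOH/MeCN, −20 °C) should give the trans-7β,8α-diol F6, and MsCl/Et3N (CH2Cl2, 0 °C) the secondary 7β-mesylate F7. LiEt3BH (THF, 0 °C → rt) deprotonates O8, which closes the 7α,8α-epoxide F8; hydride then opens it at the less substituted C7 with the C8–O bond untouched. This returns to the route at 24, which is hydrolysed as in the second stage of step 16.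

**Further compounds**
F1 | step 4 | (4aS,8aR)-antipode of 8 | O=C1C=C[C@]2(C)CCC(=O)C(C)(C)[C@@H]2C1
F2 | step 4 | (R,R)-hydrobenzoin C3 ketal of 8 | O=C1C=C[C@@]2(C)CCC3(O[C@H](c4ccccc4)[C@@H](c4ccccc4)O3)C(C)(C)[C@H]2C1
F3 | step 4 | (R,R)-hydrobenzoin C3 ketal of F1 | O=C1C=C[C@]2(C)CCC3(O[C@H](c4ccccc4)[C@@H](c4ccccc4)O3)C(C)(C)[C@@H]2C1
F4 | step 10 | C9 epimer of 17 (9α-homofarnesyl silyl enol ether) | CC(C)=CCC/C(C)=C/CC/C(C)=C/CC[C@H]1[C@@]2(C)CCC3(OCCO3)C(C)(C)[C@H]2CC(O[Si](C)(C)C)=C1C
F5 | step 10 | 8-methyl-9-homofarnesyl-Δ8-en-7-one C3 ketal | CC(C)=CCC/C(C)=C/CC/C(C)=C/CCC1=C(C)C(=O)C[C@@H]2C(C)(C)C3(OCCO3)CC[C@]12C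
F6 | step 14 | 7β,8α-diol C3 ketal | CC(C)=CCC/C(C)=C/CC/C(C)=C/CC[C@@H]1[C@@]2(C)CCC3(OCCO3)C(C)(C)[C@H]2C[C@H](O)[C@@]1(C)O
F7 | step 14 | 7β-methanesulfonate of F6 | CC(C)=CCC/C(C)=C/CC/C(C)=C/CC[C@@H]1[C@@]2(C)CCC3(OCCO3)C(C)(C)[C@H]2C[C@H](OS(C)(=O)=O)[C@@]1(C)O
F8 | step 14 | 7α,8α-epoxide C3 ketal | CC(C)=CCC/C(C)=C/CC/C(C)=C/CC[C@@H]1[C@@]2(C)CCC3(OCCO3)C(C)(C)[C@H]2C[C@H]4O[C@@]14C
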